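Ring B of 27 ← gold-catalysed 6-endo-dig closure (C7–C8) of the C6 silyl enol ether on C5 onto the C8≡C9 propynyl group on quaternary C10, with iodination of the C9–gold bond (15 → 16).
Feature used: the C6 carbinol (ketone) carbon, the C7 methylene and the tetrasubstituted C8=C9 alkene of ring B, held between trans-related C5–H and C10–CH3 of ring A.
Ring A ← Diels–Alder reaction of silyloxydiene 2 with (E)-formylcrotonate 3 (sets C5/C10 with trans arms); C4 is made quaternary by two enolate alkylations, C3 is set by hydroxyl-directed reduction, and the C6 methyl ketone is released through a 19,6-lactone.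
Side chain ← Negishi coupling at C9 with a zinc reagent that already carries the (E)-C13=C14 enoate; the C6 ketone is reduced only after 3,19-diacylation.
Order of ring formation: ring A (step 2), then ring B (step 13).

Key step: step 13

Remark: atom labels C1–C20 are those of the labdane skeleton of the target (ring A = C1–C5 and C10; ring B = C5–C10; α = face of H-5, β = face of the C10 methyl group).
Assumption: the (R)-configured oxazaborolidinium catalyst of step 2 is taken to expose the enal face that leads to the (1S,6S) adduct 4 (formyl C–H···O binding model for α-substituted enals); should the adduct prove antipodal, the (S)-catalyst is used with no other change.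

Step 1
Reactants: 1 but-3-en-2-one (methyl vinyl ketone)
Product: 2 2-[(triisopropylsilyl)oxy]buta-1,3-diene
Conditions: i-Pr3SiOTf, Et3N, Et2O, 0 °C → rt
Reagents that add atoms: triisopropylsilyl trifluoromethanesulfonate, CC(C)[Si](OS(=O)(=O)C(F)(F)F)(C(C)C)C(C)C
Why: Soft enolisation of the methyl ketone by silyl triflate and amine (silyl enol ether formation) gives the 2-silyloxydiene, the bulky silyl group making it robust enough for the strongly acidic catalyst of step 2.

Step 2
Reactants: 2 2-[(triisopropylsilyl)oxy]buta-1,3-diene; 3 ethyl (2E)-3-methyl-4-oxobut-2-enoate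
Product: 4 ethyl (1S,6S)-6-formyl-6-methyl-3-[(triisopropylsilyl)oxy]cyclohex-3-ene-1-carboxylate
Conditions: (R)-o-tolyl-CBS oxazaborolidine (20 mol%), Tf2NH (18 mol%), CH2Cl2, −78 °C
Reagents that add atoms: none
Why: Enantioselective Diels–Alder reaction under chiral oxazaborolidinium catalysis, in which the aldehyde-bound α-methyl enal reacts at its exposed face, the nucleophilic CH2 terminus next to the silyloxy carbon bonds to the ester-bearing β-carbon (oxygen ends at C3, para to C10), and suprafacial addition to the (E)-alkene fixes the formyl (C9) and ester (C6) arms trans, which sets C5 and C10 in one step.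

Step 3
Reactants: 4 ethyl (1S,6S)-6-formyl-6-methyl-3-[(triisopropylsilyl)oxy]cyclohex-3-ene-1-carboxylate
Product: 5 ethyl (1S,6S)-6-ethynyl-6-methyl-3-[(triisopropylsilyl)oxy]cyclohex-3-ene-1-carboxylate
Conditions: dimethyl (1-diazo-2-oxopropyl)phosphonate, K2CO3, EtOH, 0 °C → rt
Reagents that add atoms: dimethyl (1-diazo-2-oxopropyl)phosphonate, CC(=O)C(=[N+]=[N-])P(=O)(OC)OC
Why: Ohira–Bestmann homologation of the non-enolisable neopentyl aldehyde through the alkylidene carbene and 1,2-hydride shift should give the terminal alkyne without touching the robust silyl enol ether, ethanol as solvent avoiding ester exchange.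

Step 4
Reactants: 5 ethyl (1S,6S)-6-ethynyl-6-methyl-3-[(triisopropylsilyl)oxy]cyclohex-3-ene-1-carboxylate
Product: 7 ethyl (1S,2S)-2-ethynyl-2-methyl-5-oxocyclohex-3-ene-1-carboxylate, via α-phenylselanyl ketone 6 (not isolated)
Conditions: PhSeCl, CH2Cl2, −78 °C; then 30% H2O2, pyridine, 0 °C → rt
Reagents that add atoms: none
Why: Regiospecific α-selenenylation of the silyl enol ether at C2 followed by oxidation and selenoxide syn-elimination can only remove a C1 hydrogen and so should give the C1=C2 enone, in which C4 is the only enolisable position, under metal-free conditions that leave the terminal alkyne alone.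

Step 5
Reactants: 7 ethyl (1S,2S)-2-ethynyl-2-methyl-5-oxocyclohex-3-ene-1-carboxylate
Product: 8 ethyl (1S,2S,6RS)-2-ethynyl-6-{[(4-methoxybenzyl)oxy]methyl}-2-methyl-5-oxocyclohex-3-ene-1-carboxylate
Conditions: LiN(SiMe3)2 (1.05 equiv), THF, −78 °C; 4-MeOC6H4CH2OCH2Cl (freshly prepared), −78 → −40 °C
Reagents that add atoms: 4-methoxybenzyl chloromethyl ether, COc1ccc(COCCl)cc1
Why: Kinetic α′-deprotonation of the enone (C10 is quaternary, so there is no γ-hydrogen) by a hindered amide that does not metalate the alkyne appreciably, then C-alkylation of the cross-conjugated lithium dienolate with the chloromethyl ether (enolate alkylation), should place C19 on C4, the configuration of C4 being irrelevant because it is erased in step 6.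

Step 6
Reactants: 8 ethyl (1S,2S,6RS)-2-ethynyl-6-{[(4-methoxybenzyl)oxy]methyl}-2-methyl-5-oxocyclohex-3-ene-1-carboxylate
Product: 9 ethyl (1R,2S,6S)-6-{[(4-methoxybenzyl)oxy]methyl}-2,6-dimethyl-5-oxo-2-(prop-1-yn-1-yl)cyclohex-3-ene-1-carboxylate
Conditions: LiN(i-Pr)2 (2.3 equiv), THF, −78 °C; MeI (6 equiv), DMPU, −78 → 0 °C
Reagents that add atoms: iodomethane, CI
Why: Two equivalents of base give the C4 dienolate and the lithium acetylide, and methylation of both (enolate alkylation and acetylide alkylation) should create the C4 quaternary centre and the propynyl group in one operation, MeI approaching C4 anti to the adjacent pseudoaxial C5 ester (α face) so that methyl ends trans and the CH2O group cis to C6, as in the classical methylation of 4-alkoxycarbonyl-3-keto terpenoid enolates, while the low temperature of the C-methylation suppresses β-elimination of the alkoxide.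

Step 7
Reactants: 9 ethyl (1R,2S,6S)-6-{[(4-methoxybenzyl)oxy]methyl}-2,6-dimethyl-5-oxo-2-(prop-1-yn-1-yl)cyclohex-3-ene-1-carboxylate
Product: 10 ethyl (1R,2S,6S)-2-{[(4-methoxybenzyl)oxy]methyl}-2,6-dimethyl-3-oxo-6-(prop-1-yn-1-yl)cyclohexane-1-carboxylate
Conditions: [(Ph3P)CuH]6 (0.4 equiv), benzene, H2O (5 equiv), rt
Reagents that add atoms: none
Why: Conjugate reduction of the enone by the copper hydride (Stryker reduction) should saturate C1–C2 through the copper enolate while the internal alkyne, the ester, the ketone and the benzylic ether are left unreduced.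

Step 8
Reactants: 10 ethyl (1R,2S,6S)-2-{[(4-methoxybenzyl)oxy]methyl}-2,6-dimethyl-3-oxo-6-(prop-1-yn-1-yl)cyclohexane-1-carboxylate
Product: 11 ethyl (1R,2S,6S)-2-(hydroxymethyl)-2,6-dimethyl-3-oxo-6-(prop-1-yn-1-yl)cyclohexane-1-carboxylate
Conditions: DDQ (1.3 equiv), CH2Cl2/pH 7 buffer (10:1), 0 °C; used at once in step 9
Reagents that add atoms: none
Why: Oxidative cleavage of the 4-methoxybenzyl ether by DDQ through the benzylic oxocarbenium ion should free the C19 hydroxyl under buffered neutral conditions that avoid retro-aldol loss of formaldehyde from the β-hydroxy ketone.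

Step 9
Reactants: 11 ethyl (1R,2S,6S)-2-(hydroxymethyl)-2,6-dimethyl-3-oxo-6-(prop-1-yn-1-yl)cyclohexane-1-carboxylate
Product: 12 ethyl (1R,2S,3R,6S)-3-hydroxy-2-(hydroxymethyl)-2,6-dimethyl-6-(prop-1-yn-1-yl)cyclohexane-1-carboxylate
Conditions: Me4NBH(OAc)3 (5 equiv), MeCN/AcOH (1:1), −30 → 0 °C
Reagents that add atoms: none
Why: Hydroxyl-directed reduction (Evans–Saksena reduction), in which the C19 alkoxy(diacetoxy)borohydride delivers hydride intramolecularly to the C3 carbonyl from the face that carries C19, should place the new C3 hydroxyl trans to the CH2OH group (3α) whatever the ring conformation, the undirected ester staying intact.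

Step 10
Reactants: 12 ethyl (1R,2S,3R,6S)-3-hydroxy-2-(hydroxymethyl)-2,6-dimethyl-6-(prop-1-yn-1-yl)cyclohexane-1-carboxylate
Product: 13 (3aS,4R,7S,7aR)-4-hydroxy-3a,7-dimethyl-7-(prop-1-yn-1-yl)hexahydro-2-benzofuran-1(3H)-one
Conditions: camphorsulfonic acid (10 mol%), toluene, 80 °C
Reagents that add atoms: none
Why: Acid-catalysed lactonisation of the γ-hydroxy ester, possible only because C19 and C6 are cis on ring A, should give the cis-fused γ-lactone with loss of ethanol, which sets C6 apart from the other oxygen functions and turns the hindered ester into a more reactive acyl group.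

Step 11
Reactants: 13 (3aS,4R,7S,7aR)-4-hydroxy-3a,7-dimethyl-7-(prop-1-yn-1-yl)hexahydro-2-benzofuran-1(3H)-one
Product: 14 (3aS,4R,7S,7aR)-1,3a,7-trimethyl-7-(prop-1-yn-1-yl)octahydro-2-benzofuran-1,4-diol (lactol, C1 epimers, in equilibrium with the open hydroxy methyl ketone)
Conditions: MeLi (2.3 equiv), THF, −78 °C; aq. NH4Cl at −78 °C
Reagents that add atoms: methyllithium, [Li]C
Why: Mono-addition of methyllithium to the lactone at low temperature (the first equivalent deprotonates the C3 hydroxyl) should stop at the tetrahedral lithium lactolate, which on cold quench gives the methyl lactol, that is the masked C6 methyl ketone now carrying C7.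

Step 12
Reactants: 14 (3aS,4R,7S,7aR)-1,3a,7-trimethyl-7-(prop-1-yn-1-yl)octahydro-2-benzofuran-1,4-diol
Product: 15 triethyl[(1-{(1R,2S,3R,6S)-2,6-dimethyl-6-(prop-1-yn-1-yl)-3-[(triethylsilyl)oxy]-2-{[(triethylsilyl)oxy]methyl}cyclohexyl}ethenyl)oxy]silane
Conditions: KN(SiMe3)2 (4.5 equiv), THF, −78 → −20 °C; then Et3SiCl (5 equiv), −78 → 0 °C; Et3N-buffered work-up
Reagents that add atoms: chlorotriethylsilane, CC[Si](Cl)(CC)CC
Why: Excess base should open the lactolate to the keto alkoxide and remove a C7 proton (kinetic enolisation of the methyl ketone, C5–H being buried between two quaternary carbons), and silylation of the three oxygen anions (silyl enol ether formation and O-silylation) should give the terminal enol ether together with the C3 and C19 silyl ethers without epimerising C5.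

Step 13
Reactants: 15 triethyl[(1-{(1R,2S,3R,6S)-2,6-dimethyl-6-(prop-1-yn-1-yl)-3-[(triethylsilyl)oxy]-2-{[(triethylsilyl)oxy]methyl}cyclohexyl}ethenyl)oxy]silane
Product: 16 (4aS,7R,8S,8aS)-4-iodo-3,4a,8-trimethyl-7-[(triethylsilyl)oxy]-8-{[(triethylsilyl)oxy]methyl}-4a,5,6,7,8,8a-hexahydronaphthalen-1(2H)-one
Conditions: t-Bu3PAuCl (5 mol%), AgSbF6 (5 mol%), NIS (1.2 equiv, in portions), CH2Cl2, 4 Å MS, −20 °C → rt, dark
Reagents that add atoms: N-iodosuccinimide, O=C1CCC(=O)N1I
Why: The cationic monovalent gold complex (t-Bu3P)Au+ binds the C8≡C9 alkyne of 15 and the nucleophilic C7 of the silyl enol ether attacks C8 anti to gold, which forms the C7–C8 bond, closes ring B in the 6-endo-dig mode and leaves a C9 alkenylgold beside a silyloxocarbenium ion at C6. NIS then transfers iodine to the C9–gold bond with retention (iododeauration) and its succinimide anion takes the silyl group, so that the 9-iodo-8-en-6-one 16 and the gold cation are released; the closest known reaction type is the gold-catalysed Conia-ene-type carbocyclisation of silyl enol ethers onto alkynes with halodeauration. No stereocentre is formed, since C5 and C10 are already trans in 15 and the ring fusion simply inherits them, C5–H staying untouched because the ketone appears only at the end of the cycle under neutral conditions. The selectivity needed is 6-endo over 5-exo: attack at C9 would have to occur at a carbon neopentylic to quaternary C10 and would give a strained trans-fused hydrindanone with an exocyclic alkenylgold, whereas attack at the methyl-bearing C8, which carries positive charge better, gives the unstrained trans-decalin from the chair in which the two arms are diequatorial, and the bulky phosphine reinforces the endo mode. The closure must also outrun direct α-iodination of the enol ether by NIS, which is why NIS is added in portions at low temperature to a solution in which the alkyne is already bound to gold.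

Step 14
Reactants: 16 (4aS,7R,8S,8aS)-4-iodo-3,4a,8-trimethyl-7-[(triethylsilyl)oxy]-8-{[(triethylsilyl)oxy]methyl}-4a,5,6,7,8,8a-hexahydronaphthalen-1(2H)-one
Product: 17 (4aS,7R,8S,8aS)-7-hydroxy-8-(hydroxymethyl)-4-iodo-3,4a,8-trimethyl-4a,5,6,7,8,8a-hexahydronaphthalen-1(2H)-one
Conditions: HF·pyridine, pyridine, THF, 0 °C → rt
Reagents that add atoms: none
Why: Fluoride-mediated cleavage of the two triethylsilyl ethers by buffered HF·pyridine (desilylation) should free the C3 and C19 hydroxyls without enolising the β,γ-unsaturated ketone or touching the alkenyl iodide.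

Step 15
Reactants: 17 (4aS,7R,8S,8aS)-7-hydroxy-8-(hydroxymethyl)-4-iodo-3,4a,8-trimethyl-4a,5,6,7,8,8a-hexahydronaphthalen-1(2H)-one
Product: 18 [(1S,2R,4aS,8aS)-5-iodo-1,4a,6-trimethyl-2-[(3-methylbutanoyl)oxy]-8-oxo-1,2,3,4,4a,7,8,8a-octahydronaphthalen-1-yl]methyl 3-methylbutanoate
Conditions: 3-methylbutanoyl chloride (4 equiv), pyridine, DMAP (0.2 equiv), CH2Cl2, 0 °C → rt
Reagents that add atoms: 3-methylbutanoyl chloride, CC(C)CC(Cl)=O
Why: DMAP-catalysed acylation with the acid chloride should esterify the primary C19 and the axial secondary C3 hydroxyl while C6 is still a ketone, which is how the 3,19-diester is kept apart from the later C6 alcohol.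

Step 16
Reactants: 19 tert-butyl(but-3-yn-1-yloxy)dimethylsilane
Product: 21 2-(trimethylsilyl)ethyl (2E)-5-{[tert-butyl(dimethyl)silyl]oxy}-3-methylpent-2-enoate, via alkenylalane 20 (not isolated)
Conditions: Me3Al (2.5 equiv), Cp2ZrCl2 (0.25 equiv), CH2Cl2, 0 °C → rt; then ClCO2CH2CH2SiMe3, 0 °C → rt
Reagents that add atoms: trimethylaluminium, C[Al](C)C; 2-(trimethylsilyl)ethyl chloroformate, C[Si](C)(C)CCOC(Cl)=O
Why: Zirconium-catalysed syn-carboalumination of the terminal alkyne (Negishi carboalumination) adds methyl and aluminium cis with the metal at the terminus, and acylation of the alkenylalane by the chloroformate with retention should give the (E)-trisubstituted enoate, so the C13=C14 geometry is fixed before the coupling.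

Step 17
Reactants: 21 2-(trimethylsilyl)ethyl (2E)-5-{[tert-butyl(dimethyl)silyl]oxy}-3-methylpent-2-enoate
Product: 22 2-(trimethylsilyl)ethyl (2E)-5-hydroxy-3-methylpent-2-enoate
Conditions: camphorsulfonic acid (10 mol%), MeOH/CH2Cl2 (1:1), 0 °C
Reagents that add atoms: none
Why: Acid-catalysed methanolysis (silyl ether cleavage) should remove the primary silyl ether while the 2-(trimethylsilyl)ethyl ester, which is stable to mild acid, and the (E)-alkene, which cannot lactonise, stay intact.

Step 18
Reactants: 22 2-(trimethylsilyl)ethyl (2E)-5-hydroxy-3-methylpent-2-enoate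
Product: 23 2-(trimethylsilyl)ethyl (2E)-5-iodo-3-methylpent-2-enoate
Conditions: I2, PPh3, imidazole, CH2Cl2, 0 °C → rt
Reagents that add atoms: iodine, II
Why: Appel iodination should convert the primary alcohol into the iodide by SN2 displacement of the alkoxyphosphonium ion.

Step 19
Reactants: 18 [(1S,2R,4aS,8aS)-5-iodo-1,4a,6-trimethyl-2-[(3-methylbutanoyl)oxy]-8-oxo-1,2,3,4,4a,7,8,8a-octahydronaphthalen-1-yl]methyl 3-methylbutanoate; 23 2-(trimethylsilyl)ethyl (2E)-5-iodo-3-methylpent-2-enoate
Product: 25 2-(trimethylsilyl)ethyl (2E)-3-methyl-5-[(4aR,5S,6R,8aS)-2,5,8a-trimethyl-6-[(3-methylbutanoyl)oxy]-5-{[(3-methylbutanoyl)oxy]methyl}-4-oxo-3,4,4a,5,6,7,8,8a-octahydronaphthalen-1-yl]pent-2-enoate, via alkylzinc iodide 24 (not isolated)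
Conditions: 23, Zn dust (activated with BrCH2CH2Br and Me3SiCl), LiCl, THF, 40 °C; then 18, Pd(OAc)2 (5 mol%), SPhos (10 mol%), THF/NMP, 45 °C
Reagents that add atoms: none
Why: Direct zinc insertion into the primary iodide gives an ester-tolerant alkylzinc reagent, and palladium-catalysed sp2–sp3 Negishi coupling with a bulky biarylphosphine should join C11 to C9 of the hindered alkenyl iodide without moving the C8=C9 alkene, the ketone and the three esters being inert to the organozinc.

Step 20
Reactants: 25 2-(trimethylsilyl)ethyl (2E)-3-methyl-5-[(4aR,5S,6R,8aS)-2,5,8a-trimethyl-6-[(3-methylbutanoyl)oxy]-5-{[(3-methylbutanoyl)oxy]methyl}-4-oxo-3,4,4a,5,6,7,8,8a-octahydronaphthalen-1-yl]pent-2-enoate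
Product: 26 2-(trimethylsilyl)ethyl (2E)-5-[(4R,4aR,5S,6R,8aS)-4-hydroxy-2,5,8a-trimethyl-6-[(3-methylbutanoyl)oxy]-5-{[(3-methylbutanoyl)oxy]methyl}-3,4,4a,5,6,7,8,8a-octahydronaphthalen-1-yl]-3-methylpent-2-enoate
Conditions: NaBH4, MeOH/THF, −10 → 0 °C
Reagents that add atoms: none
Why: In this borohydride reduction hydride should attack the C6 ketone from the α face, because the β face is screened by the axial C10 methyl and C4 acyloxymethyl groups, which gives the axial 6β alcohol, while the saturated and conjugated esters are not reduced at this temperature.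

Step 21
Reactants: 26 2-(trimethylsilyl)ethyl (2E)-5-[(4R,4aR,5S,6R,8aS)-4-hydroxy-2,5,8a-trimethyl-6-[(3-methylbutanoyl)oxy]-5-{[(3-methylbutanoyl)oxy]methyl}-3,4,4a,5,6,7,8,8a-octahydronaphthalen-1-yl]-3-methylpent-2-enoate
Product: 27 (2E)-5-[(4R,4aR,5S,6R,8aS)-4-hydroxy-2,5,8a-trimethyl-6-[(3-methylbutanoyl)oxy]-5-{[(3-methylbutanoyl)oxy]methyl}-3,4,4a,5,6,7,8,8a-octahydronaphthalen-1-yl]-3-methylpent-2-enoic acid (CNP0333611.1)
Conditions: (Me2N)3S+ Me3SiF2− (TASF, 2 equiv), DMF, 0 °C → rt; aq. NH4Cl
Reagents that add atoms: none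
Why: Fluoride attack at silicon of the 2-(trimethylsilyl)ethyl ester and fragmentation to ethene, fluorotrimethylsilane and the carboxylate (β-silyl ester cleavage) should free the acid under conditions that do not hydrolyse the two 3-methylbutanoates.

Compound list
1 | but-3-en-2-one | C=CC(C)=O | starting material
2 | 2-[(triisopropylsilyl)oxy]buta-1,3-diene | C=CC(=C)O[Si](C(C)C)(C(C)C)C(C)C | intermediate
3 | ethyl (2E)-3-methyl-4-oxobut-2-enoate | CCOC(=O)/C=C(\C)C=O | starting material
4 | ethyl (1S,6S)-6-formyl-6-methyl-3-[(triisopropylsilyl)oxy]cyclohex-3-ene-1-carboxylate | O=C[C@@]1(C)CC=C(O[Si](C(C)C)(C(C)C)C(C)C)C[C@@H]1C(=O)OCC | intermediate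
5 | ethyl (1S,6S)-6-ethynyl-6-methyl-3-[(triisopropylsilyl)oxy]cyclohex-3-ene-1-carboxylate | C#C[C@@]1(C)CC=C(O[Si](C(C)C)(C(C)C)C(C)C)C[C@@H]1C(=O)OCC | intermediate
6 | ethyl (1S,2S)-2-ethynyl-2-methyl-5-oxo-4-(phenylselanyl)cyclohexane-1-carboxylate (epimers at C4) | C#C[C@@]1(C)CC([Se]c2ccccc2)C(=O)C[C@@H]1C(=O)OCC | intermediate
7 | ethyl (1S,2S)-2-ethynyl-2-methyl-5-oxocyclohex-3-ene-1-carboxylate | C#C[C@@]1(C)C=CC(=O)C[C@@H]1C(=O)OCC | intermediate
8 | ethyl (1S,2S,6RS)-2-ethynyl-6-{[(4-methoxybenzyl)oxy]methyl}-2-methyl-5-oxocyclohex-3-ene-1-carboxylate (epimers at C6) | C#C[C@@]1(C)C=CC(=O)C(COCc2ccc(OC)cc2)[C@@H]1C(=O)OCC | intermediate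
9 | ethyl (1R,2S,6S)-6-{[(4-methoxybenzyl)oxy]methyl}-2,6-dimethyl-5-oxo-2-(prop-1-yn-1-yl)cyclohex-3-ene-1-carboxylate | CC#C[C@@]1(C)C=CC(=O)[C@](C)(COCc2ccc(OC)cc2)[C@@H]1C(=O)OCC | intermediate
10 | ethyl (1R,2S,6S)-2-{[(4-methoxybenzyl)oxy]methyl}-2,6-dimethyl-3-oxo-6-(prop-1-yn-1-yl)cyclohexane-1-carboxylate | CC#C[C@@]1(C)CCC(=O)[C@](C)(COCc2ccc(OC)cc2)[C@@H]1C(=O)OCC | intermediate
11 | ethyl (1R,2S,6S)-2-(hydroxymethyl)-2,6-dimethyl-3-oxo-6-(prop-1-yn-1-yl)cyclohexane-1-carboxylate | CC#C[C@@]1(C)CCC(=O)[C@](C)(CO)[C@@H]1C(=O)OCC | intermediate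
12 | ethyl (1R,2S,3R,6S)-3-hydroxy-2-(hydroxymethyl)-2,6-dimethyl-6-(prop-1-yn-1-yl)cyclohexane-1-carboxylate | CC#C[C@@]1(C)CC[C@@H](O)[C@](C)(CO)[C@@H]1C(=O)OCC | intermediate
13 | (3aS,4R,7S,7aR)-4-hydroxy-3a,7-dimethyl-7-(prop-1-yn-1-yl)hexahydro-2-benzofuran-1(3H)-one | CC#C[C@@]1(C)CC[C@@H](O)[C@]3(C)COC(=O)[C@H]13 | intermediate
14 | (3aS,4R,7S,7aR)-1,3a,7-trimethyl-7-(prop-1-yn-1-yl)octahydro-2-benzofuran-1,4-diol (C1 epimers; lactol of the hydroxy methyl ketone) | CC#C[C@@]1(C)CC[C@@H](O)[C@]3(C)COC(C)(O)[C@H]13 | intermediate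
15 | triethyl[(1-{(1R,2S,3R,6S)-2,6-dimethyl-6-(prop-1-yn-1-yl)-3-[(triethylsilyl)oxy]-2-{[(triethylsilyl)oxy]methyl}cyclohexyl}ethenyl)oxy]silane | CC#C[C@@]2(C)CC[C@@H](O[Si](CC)(CC)CC)[C@](C)(CO[Si](CC)(CC)CC)[C@@H]2C(O[Si](CC)(CC)CC)=C | intermediate
16 | (4aS,7R,8S,8aS)-4-iodo-3,4a,8-trimethyl-7-[(triethylsilyl)oxy]-8-{[(triethylsilyl)oxy]methyl}-4a,5,6,7,8,8a-hexahydronaphthalen-1(2H)-one | CC1=C(I)[C@@]2(C)CC[C@@H](O[Si](CC)(CC)CC)[C@](C)(CO[Si](CC)(CC)CC)[C@@H]2C(=O)C1 | intermediate
17 | (4aS,7R,8S,8aS)-7-hydroxy-8-(hydroxymethyl)-4-iodo-3,4a,8-trimethyl-4a,5,6,7,8,8a-hexahydronaphthalen-1(2H)-one | CC1=C(I)[C@@]2(C)CC[C@@H](O)[C@](C)(CO)[C@@H]2C(=O)C1 | intermediate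
18 | [(1S,2R,4aS,8aS)-5-iodo-1,4a,6-trimethyl-2-[(3-methylbutanoyl)oxy]-8-oxo-1,2,3,4,4a,7,8,8a-octahydronaphthalen-1-yl]methyl 3-methylbutanoate | CC1=C(I)[C@@]2(C)CC[C@@H](OC(=O)CC(C)C)[C@](C)(COC(=O)CC(C)C)[C@@H]2C(=O)C1 | intermediate
19 | tert-butyl(but-3-yn-1-yloxy)dimethylsilane | C#CCCO[Si](C)(C)C(C)(C)C | starting material
20 | [(1E)-4-{[tert-butyl(dimethyl)silyl]oxy}-2-methylbut-1-en-1-yl]dimethylalane | C[Al](C)/C=C(C)/CCO[Si](C)(C)C(C)(C)C | intermediate
21 | 2-(trimethylsilyl)ethyl (2E)-5-{[tert-butyl(dimethyl)silyl]oxy}-3-methylpent-2-enoate | C[Si](C)(C)CCOC(=O)/C=C(C)/CCO[Si](C)(C)C(C)(C)C | intermediate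
22 | 2-(trimethylsilyl)ethyl (2E)-5-hydroxy-3-methylpent-2-enoate | C[Si](C)(C)CCOC(=O)/C=C(C)/CCO | intermediate
23 | 2-(trimethylsilyl)ethyl (2E)-5-iodo-3-methylpent-2-enoate | C[Si](C)(C)CCOC(=O)/C=C(C)/CCI | intermediate
24 | iodo{(3E)-3-methyl-5-oxo-5-[2-(trimethylsilyl)ethoxy]pent-3-en-1-yl}zinc | C[Si](C)(C)CCOC(=O)/C=C(C)/CC[Zn]I | intermediate
25 | 2-(trimethylsilyl)ethyl (2E)-3-methyl-5-[(4aR,5S,6R,8aS)-2,5,8a-trimethyl-6-[(3-methylbutanoyl)oxy]-5-{[(3-methylbutanoyl)oxy]methyl}-4-oxo-3,4,4a,5,6,7,8,8a-octahydronaphthalen-1-yl]pent-2-enoate | CC1=C(CC/C(C)=C/C(=O)OCC[Si](C)(C)C)[C@@]2(C)CC[C@@H](OC(=O)CC(C)C)[C@](C)(COC(=O)CC(C)C)[C@@H]2C(=O)C1 | intermediate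
26 | 2-(trimethylsilyl)ethyl (2E)-5-[(4R,4aR,5S,6R,8aS)-4-hydroxy-2,5,8a-trimethyl-6-[(3-methylbutanoyl)oxy]-5-{[(3-methylbutanoyl)oxy]methyl}-3,4,4a,5,6,7,8,8a-octahydronaphthalen-1-yl]-3-methylpent-2-enoate | CC1=C(CC/C(C)=C/C(=O)OCC[Si](C)(C)C)[C@@]2(C)CC[C@@H](OC(=O)CC(C)C)[C@](C)(COC(=O)CC(C)C)[C@@H]2[C@H](O)C1 | intermediate
27 | (2E)-5-[(4R,4aR,5S,6R,8aS)-4-hydroxy-2,5,8a-trimethyl-6-[(3-methylbutanoyl)oxy]-5-{[(3-methylbutanoyl)oxy]methyl}-3,4,4a,5,6,7,8,8a-octahydronaphthalen-1-yl]-3-methylpent-2-enoic acid (6β-hydroxy-3α,19-bis(3-methylbutanoyloxy)labda-8,13E-dien-15-oic acid) | CC1=C(CC/C(C)=C/C(=O)O)[C@@]2(C)CC[C@@H](OC(=O)CC(C)C)[C@](C)(COC(=O)CC(C)C)[C@@H]2[C@H](O)C1 | target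

Total step count: 21. Longest linear sequence: 18 steps (steps 1–15 and 19–21); the side-chain branch (steps 16–18) joins at step 19.

Steps most likely to fail

Step 13. The closure may go astray as a process in three ways: attack of C7 at C9 (5-exo closure) instead of C8, direct α-iodination of the enol ether by NIS before the alkyne is engaged, or loss of the enol silyl group to give the open methyl ketone. The fallback separates ring closure from iodination and sets out from 15. Stoichiometric divalent mercury (HgCl2, 1.1 equiv, with (Me3Si)2NH in CH2Cl2 at rt) induces the same Conia-ene-type carbocyclisation of the alkynyl silyl enol ether and should give the alkenylmercury chloride (4aS,7R,8S,8aS)-4-(chloromercurio)-3,4a,8-trimethyl-7-[(triethylsilyl)oxy]-8-{[(triethylsilyl)oxy]methyl}-4a,5,6,7,8,8a-hexahydronaphthalen-1(2H)-one F1. Iododemercuration of F1 with NIS in CH2Cl2 at 0 °C then comes back to the route at 16.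

Step 6. The process risk is approach of MeI to the β face of the C4 dienolate (poor or reversed facial selectivity at the new quaternary centre), with β-elimination of the 4-methoxybenzyl alkoxide from the enolate as a second loss path. The fallback reverses the order in which the two C4 substituents are introduced and sets out from 7. LiN(i-Pr)2 (2.3 equiv) and MeI first methylate C4 and the acetylide to give ethyl (1S,2S,6RS)-2,6-dimethyl-5-oxo-2-(prop-1-yn-1-yl)cyclohex-3-ene-1-carboxylate F2. The enolate of F2, which has no β-leaving group, is then alkylated with 4-methoxybenzyl chloromethyl ether (LiN(SiMe3)2, THF, −78 °C), so that the alkoxymethyl group takes the face that the second electrophile prefers; the sequence comes back to the route at 9.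

Step 19. The process risk is slow transmetalation and reductive elimination at the tetrasubstituted C9 flanked by quaternary C10, so that β-hydride elimination from the alkylpalladium intermediate (towards the conjugated dienoate) and proto-deiodination of 18 win. The fallback avoids the preformed organozinc and sets out from 18 and 23. A nickel-catalysed reductive cross-electrophile coupling of the two iodides (NiBr2(dme), 4,4′-di-tert-butyl-2,2′-bipyridine, Mn powder, DMA, rt) forms the C9–C11 bond through an alkyl radical captured at nickel and comes back to the route at 25; no new compound is made on the way (none F0).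

Further compounds
F1 | step 13 | (4aS,7R,8S,8aS)-4-(chloromercurio)-3,4a,8-trimethyl-7-[(triethylsilyl)oxy]-8-{[(triethylsilyl)oxy]methyl}-4a,5,6,7,8,8a-hexahydronaphthalen-1(2H)-one | CC1=C([Hg]Cl)[C@@]2(C)CC[C@@H](O[Si](CC)(CC)CC)[C@](C)(CO[Si](CC)(CC)CC)[C@@H]2C(=O)C1
F2 | step 6 | ethyl (1S,2S,6RS)-2,6-dimethyl-5-oxo-2-(prop-1-yn-1-yl)cyclohex-3-ene-1-carboxylate | CC#C[C@@]1(C)C=CC(=O)C(C)[C@@H]1C(=O)OCC
F0 | step 19 | none | none
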